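Ring atoms are numbered as in quinic acid: C1 carries OH and the carboxyl, C2 and C6 are CH2, and C3, C4, C5 carry oxygen (O1, O3, O4, O5 are the oxygens on those carbons). Compound numbers 1–14 are those of the list after the steps.

## Analysis of the target

Compound 14 is the triester of (−)-quinic acid with three gallic acid units: a cyclohexane ring with a hydroxyl and the free carboxylic acid on C1, 3,4,5-trihydroxybenzoyloxy groups on C3, C4 and C5, and methylenes at C2 and C6. It has four stereocentres: C3 and C5 are both R, O4 is cis to O3 and trans to O5, and the C1 hydroxyl lies on the face of O3 and O4 while the carboxyl lies on the face of O5. The sensitive groups are the three aryl esters (base-labile, and mobile while a neighbouring hydroxyl is free), the nine oxidisable pyrogallol hydroxyls and the free acid, so the end of the synthesis must be neutral and reductive, with phenols and acid carried as benzyl ethers and a benzyl ester. The aromatic rings can be bought; the difficulty is the 1,3,4,5-oxygenated ring with its fully substituted C1, to be made as one enantiomer without starting from a chiral ring. The strategy rests on C3 and C5 having the same absolute sense: once C4 is a carbonyl carbon, the two arms leaving C1 (C2–C3 and C6–C5) are identical in constitution and configuration. The ketone has no true twofold axis, because C1 bears two different groups, but exchanging hydroxyl and ester at C1 gives a structure that a half-turn about the line through C1 and C4 superimposes on the original, so neither C1 nor C4 is stereogenic at that stage. The four stereocentres therefore shrink to two C–O centres of one sense, which one chiral catalyst can set on a mirror-symmetric ketone, and one relative relation (O4 against the C1 substituents), which is left to a reduction.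

## Retrosynthetic reasoning

14 to 13. The ten O–benzyl bonds (nine aryl ethers and the C1 ester) are cut first. A single neutral hydrogenolysis is the only kind of final step that the galloyl esters and the free pyrogallols tolerate, so everything acidic is masked as benzyl.

13 to 11 and 12. The three acyl C–O bonds at O3, O4 and O5 are cut. The aromatic part is then the commercial acid chloride 12, used three times, and the ring is reduced to benzyl quinate 11. The forward acylation has to take the three secondary hydroxyls and leave the hindered tertiary C1 hydroxyl alone.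

11 to 10 to 9. The O3–H and O5–H bonds are traced back to O–N bonds, and the C4–H bond to a carbonyl. This returns the ring to the ketone 9, in which C1 and C4 are not stereogenic. Forward, reductive N–O cleavage is trivial. The hydride reduction must place O4 cis to the C1 hydroxyl, and this can only come from the conformation of 9, because the two carbonyl faces differ only through C1.

9 to 6 and two molecules of 7 (key disconnection). The C3–O and C5–O bonds are cut. They are the only bonds α to the carbonyl, and an enamine made from 6 and a chiral amino-acid catalyst can form both with the same absolute sense. Cutting here removes all stereochemistry in one retrosynthetic step and leaves the achiral, mirror-symmetric ketone 6.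

6 to 5 to 3. The ketone is masked as its ethylene ketal, and the C1–O bond is cut back to the ester enolate 4 of 3. C1 is thus completed by an electrophilic hydroxylation while the molecule is achiral, so no selectivity question arises.

3 to 1. The benzyl ester O–C bond is cut, leaving the commercial ketal acid 1. Benzyl is introduced at the start because it is the one ester that falls in the final hydrogenolysis.

## Alternatives that were turned down

Alternative 1: The C1–C2 ring bond is disconnected, so that the carbocycle is traced back to the six-membered lactone 5,6-trans-3-(benzyloxy)-5-(tert-butyldimethylsilyloxy)-6-vinyloxan-2-one A2.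
- Forward step: O-silylation of the lactone enolate of A2 and Ireland–Claisen rearrangement, through a boat because the ketene acetal is endocyclic, would contract the ring to 1-(benzyloxy)-5-(tert-butyldimethylsilyloxy)cyclohex-3-ene-1-carboxylic acid A1 with the carboxyl cis to the silyloxy group.
- For: the fully substituted C1 is set relative to C5 by a stereospecific intramolecular event. The C3=C4 alkene of A1 is placed for a syn-dihydroxylation anti to the C5 silyloxy group. On the C1/C4 relation this is stronger than the chosen route, which relies on a conformational preference in step 5.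
- Against: A2 carries two stereocentres that must first be made enantioselectively on an open chain. C1 has to carry a benzyl ether throughout. After A1, esterification, dihydroxylation and desilylation are still needed before the acylation stage.
- Comparison: the sequence would be roughly twice as long. The chosen route reaches the triol stage 11 in six steps, because C1 is built while the molecule is achiral and both C–O stereocentres come from one catalytic step.

Alternative 2: The C1–O and C4–O bonds are cut together, leading back to benzyl (5R)-5-(tert-butyldimethylsilyloxy)cyclohexa-1,3-diene-1-carboxylate A4.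
- Forward step: [4+2] addition of singlet dioxygen A5 across C1 and C4 of A4, on the face away from the silyloxy group, would give benzyl 8-(tert-butyldimethylsilyloxy)-2,3-dioxabicyclo[2.2.2]oct-5-ene-1-carboxylate A3. Reduction of the O–O bond would release O1 and O4 cis to each other and trans to O5.
- For: the cis O1/O4 relation, which the chosen route must win in step 5, is guaranteed by the peroxide bridge. Two C–O bonds, one of them at the fully substituted carbon, form at once. On these points the alternative is stronger.
- Against: A4 is an ester-conjugated, electron-poor diene, a poor partner for electrophilic A5, with allylic hydrogens open to ene reaction. A4 can aromatise by loss of its silyloxy group and must itself be made as one enantiomer. The remaining alkene of A3 must still become a C3–O bond with C2 as methylene and O3 cis to O4, a regio- and stereoselective hydration for which the structure offers no clear handle.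
- Comparison: the chosen route oxygenates C3 and C5 directly at saturated carbons with catalyst control and has no such unresolved functionalisation.

Alternative 3: The cuts lie inside the three aromatic rings, each split into a two-carbon alkyne piece and a four-carbon furan piece. This leads back to benzyl 3,4,5-tri-O-propioloylquinate A7 and 3,4-bis(benzyloxy)furan A8.
- Forward step: three Diels–Alder additions of A8 to the alkynoates of A7, then acid-induced opening of the oxygen-bridged adducts to phenols, would give benzyl 3,4,5-tris-O-[3,4-bis(benzyloxy)-5-hydroxybenzoyl]quinate A6.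
- For: three rings are made in one operation. The slim propioloyl groups should go onto the crowded O3/O4/O5 triad more easily than the bulky aroyl group of 12, a real advantage over step 7.
- Against: A7 is an ester of 11, so the whole stereochemical problem of the ring is left to another route. A one-step acylation with a commercial acid chloride is replaced by a threefold cycloaddition and aromatisation. The bridge must open in the same direction three times (hydroxyl meta, not ortho, to the ester), under acid and heat in the presence of three esters. A8 is an electron-rich, sensitive furan.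
- Comparison: the chosen strategy spends its key step on the ring stereocentres, where the difficulty is, and buys the aromatic rings.

Key step: step 4

Assumption: 1, the ethylene ketal of 4-oxocyclohexane-1-carboxylic acid, is taken as a catalogue compound; if it is not, ketalisation of that keto acid supplies it in one extra step.

## Route

Step 1
Reactants: 1 1,4-dioxaspiro[4.5]decane-8-carboxylic acid
Product: 3 benzyl 1,4-dioxaspiro[4.5]decane-8-carboxylate, via potassium carboxylate 2 (not isolated)
Conditions: BnBr (1.1 equiv), K2CO3 (1.5 equiv), DMF, 23 °C
Reagents that add atoms: benzyl bromide, BrCc1ccccc1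
Why: Carboxylate O-alkylation (SN2) with a benzylic bromide; the ketal is inert to carbonate, and the benzyl ester is chosen because it is released in the final hydrogenolysis.

Step 2
Reactants: 3 benzyl 1,4-dioxaspiro[4.5]decane-8-carboxylate
Product: 5 benzyl 8-hydroxy-1,4-dioxaspiro[4.5]decane-8-carboxylate, via lithium ester enolate 4 (not isolated)
Conditions: LiN(iPr)2 (1.2 equiv), THF, −78 °C; 2-(phenylsulfonyl)-3-phenyloxaziridine (1.3 equiv), −78 °C; aq NH4Cl at −78 °C
Reagents that add atoms: 2-(phenylsulfonyl)-3-phenyloxaziridine, O=S(=O)(c1ccccc1)N1OC1c1ccccc1
Why: Ester enolate α-hydroxylation with an N-sulfonyloxaziridine: the only α-hydrogen is removed and the fully substituted enolate attacks the oxaziridine oxygen. The carbon lies on the mirror plane of the molecule, so no stereocentre is created, and the ketal keeps the C4 carbonyl out of the enolate chemistry.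

Step 3
Reactants: 5 benzyl 8-hydroxy-1,4-dioxaspiro[4.5]decane-8-carboxylate
Product: 6 benzyl 1-hydroxy-4-oxocyclohexane-1-carboxylate
Conditions: 1 M aq HCl, THF, 23 °C
Reagents that add atoms: water, O
Why: Acid-catalysed ketal hydrolysis; the benzyl ester and the tertiary alcohol survive dilute acid at room temperature. The hydroxyl is γ to the new carbonyl, so neither retro-aldol cleavage nor elimination is open.

Step 4
Reactants: 6 benzyl 1-hydroxy-4-oxocyclohexane-1-carboxylate, 7 nitrosobenzene
Product: 9 benzyl (3R,5R)-3,5-bis(anilinooxy)-1-hydroxy-4-oxocyclohexane-1-carboxylate, via mono(anilinooxy) ketone 8 (not isolated)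
Conditions: L-proline, (S)-pyrrolidine-2-carboxylic acid (30 mol %), 7 (3.0 equiv in all, added as a DMF solution over 24 h by syringe pump), DMF, 0 °C
Reagents that add atoms: nitrosobenzene (second molecule of 7), O=Nc1ccccc1
Why: L-Proline condenses with the C4 ketone to an enamine towards C3 or C5; its carboxylic acid hydrogen-bonds to the nitrogen of 7, so the enamine carbon attacks the nitroso oxygen (O- and not N-selectivity) on the enamine face next to the acid, and hydrolysis releases the (3R)-α-anilinooxy ketone 8 and the catalyst. The closest known reaction is the proline-catalysed α-aminoxylation of cyclohexanones with nitrosobenzene, established for 4,4-disubstituted ketones and for the α,α′-double reaction; no ring is closed. Because 6 has a mirror plane through C1 and C4, it does not matter which α-methylene reacts first: 8 forms as two C1 epimers (new oxygen cis or trans to the C1 hydroxyl), each with R at the new carbon. In the second cycle the enamine forms on the unsubstituted α′ side, away from the anilinooxy group, a second molecule of 7 is taken up and the catalyst again imposes R, matched by the substrate's own preference for attack anti to the pseudoaxial α-substituent, so both epimers of 8 give the same trans-(3R,5R) product 9, in which the two ring arms of C1 are identical and C1 is no longer stereogenic. Both new stereocentres are thus set by the catalyst alone, and the trans relation follows from two additions of the same sense. Any (3S) material from the first cycle is carried mainly into the separable cis diastereomers, so the enantiomeric purity of 9 should exceed that of a single addition. Slow addition keeps the concentration of 7 low and limits its self-condensation, and the C1 hydroxyl, being γ to the carbonyl, cannot interfere through retro-aldol or elimination chemistry.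

Step 5
Reactants: 9 benzyl (3R,5R)-3,5-bis(anilinooxy)-1-hydroxy-4-oxocyclohexane-1-carboxylate
Product: 10 benzyl (3R,5R)-3,5-bis(anilinooxy)-1,4-dihydroxycyclohexane-1-carboxylate (C4 hydroxyl cis to O3 and to the C1 hydroxyl)
Conditions: NaBH4 (1.5 equiv), THF/MeOH (4:1), −78 → −40 °C
Reagents that add atoms: none
Why: Borohydride reduction of a cyclohexanone under conformational control: 9 should sit in the quinate-type chair with CO2Bn equatorial and the C1 hydroxyl axial and hydrogen-bonded to the syn-axial oxygen on C3, and hydride enters axially, antiperiplanar to that axial C3–O bond (Felkin–Anh and torsional preference). This gives the equatorial C4 hydroxyl cis to O3 and to the C1 hydroxyl and trans to O5; a chiral reductant could not do better, since the two carbonyl faces are interchanged by the local symmetry of the C3/C5 pair and differ only through C1. Ester and N–O bonds are inert to NaBH4 at this temperature.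

Step 6
Reactants: 10 benzyl (3R,5R)-3,5-bis(anilinooxy)-1,4-dihydroxycyclohexane-1-carboxylate
Product: 11 benzyl (−)-quinate, benzyl (3R,5R)-1,3,4,5-tetrahydroxycyclohexane-1-carboxylate with O4 cis to O3 and to the C1 hydroxyl
Conditions: Zn dust (10 equiv), AcOH/THF (1:1), 23 °C
Reagents that add atoms: none
Why: Dissolving-metal reduction cleaves the weak N–O bonds of the two O-alkyl-N-arylhydroxylamines to the alcohols and aniline; C–O bonds, the benzyl ester and all stereocentres are untouched.

Step 7
Reactants: 11 benzyl (−)-quinate, 12 3,4,5-tris(benzyloxy)benzoyl chloride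
Product: 13 benzyl 3,4,5-tris-O-[3,4,5-tris(benzyloxy)benzoyl]quinate
Conditions: 12 (3.6 equiv in all), pyridine (10 equiv), DMAP (0.3 equiv), CH2Cl2, 0 → 23 °C
Reagents that add atoms: 3,4,5-tris(benzyloxy)benzoyl chloride (second and third molecules of 12), O=C(Cl)c1cc(OCc2ccccc2)c(OCc2ccccc2)c(OCc2ccccc2)c1.O=C(Cl)c1cc(OCc2ccccc2)c(OCc2ccccc2)c(OCc2ccccc2)c1
Why: DMAP-catalysed acylation through the N-acylpyridinium ion takes the three secondary hydroxyls, one molecule of 12 each; the tertiary C1 hydroxyl next to the ester is too hindered and too electron-poor to compete at this stoichiometry. Acyl migration among O3, O4 and O5 is without consequence because all three receive the same group.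

Step 8
Reactants: 13 benzyl 3,4,5-tris-O-[3,4,5-tris(benzyloxy)benzoyl]quinate
Product: 14 3,4,5-tri-O-galloylquinic acid (CNP0148451.1)
Conditions: H2 (1 atm), Pd/C (10 wt % Pd), THF/MeOH (1:1), 23 °C; filtration and evaporation under argon
Reagents that add atoms: none
Why: Hydrogenolysis removes the nine aryl benzyl ethers and the benzyl ester under neutral conditions; the aroyl esters of secondary alcohols, the tertiary alcohol and the ring stereocentres are inert, and the absence of base prevents ester migration or hydrolysis.

## Compound list

1 | 1,4-dioxaspiro[4.5]decane-8-carboxylic acid | OC(=O)C1CCC2(CC1)OCCO2 | starting material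
2 | potassium 1,4-dioxaspiro[4.5]decane-8-carboxylate | [K+].[O-]C(=O)C1CCC2(CC1)OCCO2 | intermediate
3 | benzyl 1,4-dioxaspiro[4.5]decane-8-carboxylate | O=C(OCc1ccccc1)C1CCC2(CC1)OCCO2 | intermediate
4 | lithium enolate of 3, lithium (benzyloxy)(1,4-dioxaspiro[4.5]decan-8-ylidene)methanolate | [Li]OC(OCc1ccccc1)=C1CCC2(CC1)OCCO2 | intermediate
5 | benzyl 8-hydroxy-1,4-dioxaspiro[4.5]decane-8-carboxylate | O=C(OCc1ccccc1)C1(O)CCC2(CC1)OCCO2 | intermediate
6 | benzyl 1-hydroxy-4-oxocyclohexane-1-carboxylate | O=C1CCC(O)(C(=O)OCc2ccccc2)CC1 | intermediate
7 | nitrosobenzene | O=Nc1ccccc1 | starting material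
8 | benzyl (3R)-3-(anilinooxy)-1-hydroxy-4-oxocyclohexane-1-carboxylate (both C1 epimers; C1 left undefined) | O=C1CCC(O)(C(=O)OCc2ccccc2)C[C@H]1ONc1ccccc1 | intermediate
9 | benzyl (3R,5R)-3,5-bis(anilinooxy)-1-hydroxy-4-oxocyclohexane-1-carboxylate | c1ccccc1NO[C@@H]2CC(O)(C(=O)OCc3ccccc3)C[C@@H](ONc3ccccc3)C2=O | intermediate
10 | benzyl (3R,5R)-3,5-bis(anilinooxy)-1,4-dihydroxycyclohexane-1-carboxylate, C4 hydroxyl cis to O3 and to the C1 hydroxyl | c1ccccc1NO[C@@H]1C[C@](O)(C(=O)OCc2ccccc2)C[C@@H](ONc2ccccc2)[C@H]1O | intermediate
11 | benzyl (−)-quinate, benzyl (3R,5R)-1,3,4,5-tetrahydroxycyclohexane-1-carboxylate, O4 cis to O3 and to the C1 hydroxyl | O[C@@H]1C[C@](O)(C(=O)OCc2ccccc2)C[C@@H](O)[C@H]1O | intermediate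
12 | 3,4,5-tris(benzyloxy)benzoyl chloride | O=C(Cl)c1cc(OCc2ccccc2)c(OCc2ccccc2)c(OCc2ccccc2)c1 | starting material
13 | benzyl 3,4,5-tris-O-[3,4,5-tris(benzyloxy)benzoyl]quinate | O=C(O[C@@H]1C[C@](O)(C(=O)OCc2ccccc2)C[C@@H](OC(=O)c2cc(OCc3ccccc3)c(OCc3ccccc3)c(OCc3ccccc3)c2)[C@H]1OC(=O)c1cc(OCc2ccccc2)c(OCc2ccccc2)c(OCc2ccccc2)c1)c1cc(OCc2ccccc2)c(OCc2ccccc2)c(OCc2ccccc2)c1 | intermediate
14 | 3,4,5-tri-O-galloylquinic acid, (3R,5R)-1-hydroxy-3,4,5-tris[(3,4,5-trihydroxybenzoyl)oxy]cyclohexane-1-carboxylic acid, O4 cis to O3 and to the C1 hydroxyl | O=C(O[C@@H]1C[C@](O)(C(=O)O)C[C@@H](OC(=O)c2cc(O)c(O)c(O)c2)[C@H]1OC(=O)c1cc(O)c(O)c(O)c1)c1cc(O)c(O)c(O)c1 | target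

## Step count and least certain steps

Total: 8 steps. Longest linear sequence: 8 steps (1 to 14); the route is fully linear, with 7 and 12 bought and L-proline used as a bought catalyst.

Step 4 (key step). The most likely failure is that the second aminoxylation lags behind the first: the enamine of 8 is more hindered and less nucleophilic. Nitrosobenzene would then be lost to self-condensation, and the α-anilinooxy ketones could fragment by base-induced N–O cleavage before or during isolation. The free hydroxy ester is also an untested spectator. Fallback, setting out from 6: the two C–O bonds would be made as stable benzoates by primary-amine-catalysed α-benzoyloxylation with dibenzoyl peroxide, the catalyst being a 9-amino-9-deoxy-epi-cinchona amine as its acid salt, taken in the pseudoenantiomeric series that gives the R ester. This would give first benzyl (3R)-3-(benzoyloxy)-1-hydroxy-4-oxocyclohexane-1-carboxylate F1, and with a second portion of peroxide benzyl (3R,5R)-3,5-bis(benzoyloxy)-1-hydroxy-4-oxocyclohexane-1-carboxylate F2; the same convergence of C1 epimers applies. NaBH4 reduction under the conformational control of step 5 would give benzyl 3,5-di-O-benzoylquinate F3, and transesterification of the benzoates with benzyl alcohol (catalytic K2CO3) returns to the route at 11.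

Step 5. Poor facial selectivity is the risk. The two carbonyl faces differ only through the remote C1 substituents, so the outcome follows the chair population. If the chair with axial CO2Bn is more populated than expected, for instance because methanol breaks the O1–H···O3 hydrogen bond, hydride adds to the other face. No chiral reagent can correct this. Fallback, setting out from 9: the epimer is used rather than discarded. The reduction gives the C4 epimer of 10, benzyl (3R,5R)-3,5-bis(anilinooxy)-1,4-dihydroxycyclohexane-1-carboxylate F4, with the C4 hydroxyl trans to the C1 hydroxyl. Its only secondary hydroxyl would undergo Mitsunobu esterification with 3,4,5-tris(benzyloxy)benzoic acid (PPh3, diisopropyl azodicarboxylate), which inverts C4 and installs the C4 gallate in one step, giving benzyl (3R,5R)-3,5-bis(anilinooxy)-1-hydroxy-4-[3,4,5-tris(benzyloxy)benzoyloxy]cyclohexane-1-carboxylate F5 of quinate configuration. Zn in AcOH would then give benzyl 4-O-[3,4,5-tris(benzyloxy)benzoyl]quinate F6, and acylation of O3 and O5 with 12 rejoins the route at 13.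

Step 7. Acylation may stop short at O4, which becomes flanked by two large aroyloxy groups, or at the axial O3. Forcing conditions would then begin to acylate the C1 hydroxyl. Fallback, setting out from 11: the phenol protection is changed. The more electrophilic and less bulky 3,4,5-triacetoxybenzoyl chloride (pyridine, DMAP) would give benzyl 3,4,5-tris-O-(3,4,5-triacetoxybenzoyl)quinate F7. Hydrazinolysis of the nine phenolic acetates (hydrazine hydrate, THF, 0 °C, under argon), which is much faster than attack on the aroyl esters, would give benzyl 3,4,5-tri-O-galloylquinate F8, and hydrogenolysis of the single benzyl ester over Pd/C arrives at 14.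

Step 2. The hindered, fully substituted enolate may be hydroxylated incompletely, or may add to the sulfonimine formed from the oxidant. Fallback, setting out from 1: the dianion of the acid (LiN(iPr)2, 2.2 equiv, THF) would be oxygenated with O2 and the hydroperoxide reduced with P(OEt)3, giving 8-hydroxy-1,4-dioxaspiro[4.5]decane-8-carboxylic acid F9. O-Benzylation of the carboxyl group of F9 (BnBr, K2CO3, DMF) rejoins the route at 5.

## Further compounds

F1 | step 4 | benzyl (3R)-3-(benzoyloxy)-1-hydroxy-4-oxocyclohexane-1-carboxylate (both C1 epimers) | O=C1CCC(O)(C(=O)OCc2ccccc2)C[C@H]1OC(=O)c1ccccc1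
F2 | step 4 | benzyl (3R,5R)-3,5-bis(benzoyloxy)-1-hydroxy-4-oxocyclohexane-1-carboxylate | O=C(O[C@@H]1CC(O)(C(=O)OCc2ccccc2)C[C@@H](OC(=O)c2ccccc2)C1=O)c1ccccc1
F3 | step 4 | benzyl 3,5-di-O-benzoylquinate | O=C(O[C@@H]1C[C@](O)(C(=O)OCc2ccccc2)C[C@@H](OC(=O)c2ccccc2)[C@H]1O)c1ccccc1
F4 | step 5 | benzyl (3R,5R)-3,5-bis(anilinooxy)-1,4-dihydroxycyclohexane-1-carboxylate, C4 hydroxyl trans to the C1 hydroxyl (C4 epimer of 10) | c1ccccc1NO[C@@H]1C[C@](O)(C(=O)OCc2ccccc2)C[C@@H](ONc2ccccc2)[C@@H]1O
F5 | step 5 | benzyl (3R,5R)-3,5-bis(anilinooxy)-1-hydroxy-4-[3,4,5-tris(benzyloxy)benzoyloxy]cyclohexane-1-carboxylate, quinate configuration | c1ccccc1NO[C@@H]1C[C@](O)(C(=O)OCc2ccccc2)C[C@@H](ONc2ccccc2)[C@H]1OC(=O)c1cc(OCc2ccccc2)c(OCc2ccccc2)c(OCc2ccccc2)c1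
F6 | step 5 | benzyl 4-O-[3,4,5-tris(benzyloxy)benzoyl]quinate | O[C@@H]1C[C@](O)(C(=O)OCc2ccccc2)C[C@@H](O)[C@H]1OC(=O)c1cc(OCc2ccccc2)c(OCc2ccccc2)c(OCc2ccccc2)c1
F7 | step 7 | benzyl 3,4,5-tris-O-(3,4,5-triacetoxybenzoyl)quinate | O=C(O[C@@H]1C[C@](O)(C(=O)OCc2ccccc2)C[C@@H](OC(=O)c2cc(OC(C)=O)c(OC(C)=O)c(OC(C)=O)c2)[C@H]1OC(=O)c1cc(OC(C)=O)c(OC(C)=O)c(OC(C)=O)c1)c1cc(OC(C)=O)c(OC(C)=O)c(OC(C)=O)c1
F8 | step 7 | benzyl 3,4,5-tri-O-galloylquinate | O=C(O[C@@H]1C[C@](O)(C(=O)OCc2ccccc2)C[C@@H](OC(=O)c2cc(O)c(O)c(O)c2)[C@H]1OC(=O)c1cc(O)c(O)c(O)c1)c1cc(O)c(O)c(O)c1
F9 | step 2 | 8-hydroxy-1,4-dioxaspiro[4.5]decane-8-carboxylic acid | OC(=O)C1(O)CCC2(CC1)OCCO2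
A1 | alternative 1 | 1-(benzyloxy)-5-(tert-butyldimethylsilyloxy)cyclohex-3-ene-1-carboxylic acid, silyloxy cis to the carboxyl | CC(C)(C)[Si](C)(C)O[C@@H]1C[C@](OCc2ccccc2)(C(=O)O)CC=C1
A2 | alternative 1 | 5,6-trans-3-(benzyloxy)-5-(tert-butyldimethylsilyloxy)-6-vinyloxan-2-one (C3 configuration immaterial) | CC(C)(C)[Si](C)(C)O[C@@H]1CC(OCc2ccccc2)C(=O)O[C@H]1C=C
A3 | alternative 2 | benzyl 8-(tert-butyldimethylsilyloxy)-2,3-dioxabicyclo[2.2.2]oct-5-ene-1-carboxylate, silyloxy anti to the peroxide bridge | CC(C)(C)[Si](C)(C)O[C@@H]1C[C@]2(C(=O)OCc3ccccc3)C=C[C@H]1OO2
A4 | alternative 2 | benzyl (5R)-5-(tert-butyldimethylsilyloxy)cyclohexa-1,3-diene-1-carboxylate | CC(C)(C)[Si](C)(C)O[C@@H]1CC(C(=O)OCc2ccccc2)=CC=C1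
A5 | alternative 2 | singlet dioxygen | O=O
A6 | alternative 3 | benzyl 3,4,5-tris-O-[3,4-bis(benzyloxy)-5-hydroxybenzoyl]quinate | O=C(O[C@@H]1C[C@](O)(C(=O)OCc2ccccc2)C[C@@H](OC(=O)c2cc(O)c(OCc3ccccc3)c(OCc3ccccc3)c2)[C@H]1OC(=O)c1cc(O)c(OCc2ccccc2)c(OCc2ccccc2)c1)c1cc(O)c(OCc2ccccc2)c(OCc2ccccc2)c1
A7 | alternative 3 | benzyl 3,4,5-tri-O-propioloylquinate | C#CC(=O)O[C@@H]1C[C@](O)(C(=O)OCc2ccccc2)C[C@@H](OC(=O)C#C)[C@H]1OC(=O)C#C
A8 | alternative 3 | 3,4-bis(benzyloxy)furan | c1occ(OCc2ccccc2)c1OCc1ccccc1
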